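**Retrosynthetic overview**
1. Teferin ⇒ vanillic acid (built from catechol) + jaeschkeanadiol, by acylation of the secondary C6–OH.
2. Jaeschkeanadiol ⇒ C6 ketone of the hydroazulene (hydroxyl-directed anti reduction) ⇒ key step: one-carbon ring expansion of a trans-hydrindenone by 1,2-shift of the alkenyl carbon (six → seven ring, C8=C9 placed β,γ).
3. trans-Hydrindenone ⇒ (α-methylation, dehydrogenation) β-silyloxy ketone ⇒ 1,2-hydride shift of a directed epoxy alcohol, which sets C4–O anti to C5–H and the trans ring fusion.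
4. Bicyclic enone ⇒ 3-methylcyclohex-2-en-1-one + ketone homoenolate from 1-isopropylcyclopropanol: enantioselective conjugate addition/aldol condensation sets the quaternary carbon and closes the five-membered ring.
5. Ring order: six-membered ring (bought) → five-membered ring (annulation) → seven-membered ring (ring expansion).

Assumption: atom labels C1–C10 follow daucane numbering (C1 methyl-bearing ring-fusion carbon, C4 isopropyl carbinol carbon, C5 ring-fusion CH, C6 ester carbon, C8 methyl-bearing olefinic carbon), and "methyl face" means the face of the bicycle carrying the C1 methyl group.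

**Step 1**
Reactants: 1 methyl 2-methylpropanoate
Product: 2 1-(propan-2-yl)cyclopropan-1-ol
Conditions: EtMgBr (2.4 equiv), Ti(OiPr)4 (20 mol %), Et2O, 0 → 23 °C
Reagents that add atoms: ethylmagnesium bromide, CC[Mg]Br
Why: Kulinkovich cyclopropanation: the titanacyclopropane made from EtMgBr and Ti(OiPr)4 adds twice to the ester carbonyl to give the 1-substituted cyclopropanol; no stereocentre is formed.

**Step 2**
Reactants: 2 1-(propan-2-yl)cyclopropan-1-ol; 3 3-methylcyclohex-2-en-1-one
Product: 6 (7aS)-7a-methyl-3-(propan-2-yl)-1,2,5,6,7,7a-hexahydro-4H-inden-4-one, via zinc homoenolate 4 (not isolated), via aldol adduct 5 (not isolated)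
Conditions: 2 (2.4 equiv), Et2Zn (1.2 equiv), THF, 23 °C; Cu(OTf)2 (5 mol %), chiral imidazolinium salt L1 (6 mol %; C1-symmetric, N-mesityl/N-(2-sulfonatoaryl), 4,5-diphenyl backbone, antipode that gives 6), 3, −30 → 0 °C; then TsOH·H2O (cat.), PhMe, 80 °C
Reagents that add atoms: none
Why: Proposed new method: the zinc cyclopropoxide of 2 ring-opens to homoenolate 4, C–Zn to C–Cu transmetalation gives a chiral NHC–alkylcopper (monovalent copper) that adds to the zinc-activated enone through a trivalent copper intermediate, and reductive elimination forms the C1–C2 bond and the quaternary centre on the face chosen by L1 (sense to be confirmed by correlation); the zinc enolate then closes the five-membered ring by aldol addition to the isopropyl ketone (5) and acid dehydrates it to 6; the closest known reaction types are copper–NHC-catalysed conjugate addition of dialkylzincs to 3-methylcycloalkenones and racemic conjugate addition/aldol reactions of cyclopropanol-derived zinc homoenolates.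

**Step 3**
Reactants: 6 (7aS)-7a-methyl-3-(propan-2-yl)-1,2,5,6,7,7a-hexahydro-4H-inden-4-one
Product: 7 (4R,7aS)-7a-methyl-3-(propan-2-yl)-2,4,5,6,7,7a-hexahydro-1H-inden-4-ol
Conditions: NaBH4, CeCl3·7H2O, MeOH, −78 → 0 °C
Reagents that add atoms: none
Why: Luche 1,2-reduction: hydride adds anti to the pseudo-axial angular methyl, so the new C6 hydroxyl (4R) ends up on the methyl face.

**Step 4**
Reactants: 7 (4R,7aS)-7a-methyl-3-(propan-2-yl)-2,4,5,6,7,7a-hexahydro-1H-inden-4-ol
Product: 8 3,3a-epoxide of 7 (oxirane oxygen, C4 hydroxyl of the indene numbering and 7a-methyl all on one face)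
Conditions: VO(acac)2 (5 mol %), t-BuOOH, CH2Cl2, 0 → 23 °C
Reagents that add atoms: tert-butyl hydroperoxide, CC(C)(C)OO
Why: Vanadium-catalysed hydroxyl-directed epoxidation delivers oxygen to the tetrasubstituted alkene syn to the allylic OH, i.e. on the methyl face, which fixes the C4–O configuration of the target.

**Step 5**
Reactants: 8 3,3a-epoxide of 7
Product: 10 (3R,3aR,7aS)-7a-methyl-3-(propan-2-yl)-3-[(trimethylsilyl)oxy]octahydro-4H-inden-4-one, via epoxy silyl ether 9 (not isolated)
Conditions: TMSOTf (2.2 equiv), i-Pr2NEt (3 equiv), CH2Cl2, −78 → −40 °C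
Reagents that add atoms: trimethylsilyl trifluoromethanesulfonate, C[Si](C)(C)OS(=O)(=O)C(F)(F)F
Why: Silyl-triflate-promoted epoxide opening with concerted 1,2-hydride shift (non-aldol aldol, semipinacol type): after O-silylation the C6–H anti-periplanar to the activated C5–O bond migrates with inversion at C5, which gives the trans ring fusion (H5 anti to the C4 oxygen and to the methyl) and the C6 ketone, the silyl group ending on the C4 oxygen.

**Step 6**
Reactants: 10 (3R,3aR,7aS)-7a-methyl-3-(propan-2-yl)-3-[(trimethylsilyl)oxy]octahydro-4H-inden-4-one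
Product: 11 5-methyl derivative of 10 (both C5 epimers of the indene numbering)
Conditions: LiN(i-Pr)2 (1.1 equiv), THF, −78 °C; MeI, −78 → −20 °C
Reagents that add atoms: iodomethane, CI
Why: Kinetic enolate alkylation: the base removes a proton from the accessible CH2 (the ring-fusion CH sits between two fully substituted carbons), MeI alkylates there, and the new stereocentre is erased in step 7.

**Step 7**
Reactants: 11 5-methyl derivative of 10
Product: 13 (3R,3aR,7aR)-5,7a-dimethyl-3-(propan-2-yl)-3-[(trimethylsilyl)oxy]-1,2,3,3a,7,7a-hexahydro-4H-inden-4-one, via silyl enol ether 12 (not isolated)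
Conditions: LiN(i-Pr)2 (1.2 equiv), TMSCl, THF, −78 °C; Pd(OAc)2 (1.1 equiv), MeCN, 23 °C
Reagents that add atoms: none
Why: Saegusa–Ito dehydrogenation of the regiodefined silyl enol ether by divalent palladium gives the 2-methyl enone without enolising the ring-fusion CH.

**Step 8**
Reactants: 13 (3R,3aR,7aR)-5,7a-dimethyl-3-(propan-2-yl)-3-[(trimethylsilyl)oxy]-1,2,3,3a,7,7a-hexahydro-4H-inden-4-one
Product: 16 (3R,3aR,8aR)-6,8a-dimethyl-3-(propan-2-yl)-3-[(trimethylsilyl)oxy]-2,3,3a,5,8,8a-hexahydroazulen-4(1H)-one, via carbinolate 14 (not isolated), via dienolate 15 (not isolated)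
Conditions: CH2Br2, lithium 2,2,6,6-tetramethylpiperidide, THF, −90 °C; n-BuLi, −90 → −20 °C; AcOH, −78 °C; used crude
Reagents that add atoms: dibromomethane, BrCBr
Why: One-carbon ring enlargement through a β-oxido carbenoid: after Br/Li exchange the alkenyl carbon C8 shifts from C6 to the carbenoid carbon with loss of LiBr (1,2-shift, six → seven ring), and kinetic α-protonation of dienolate 15 leaves C8=C9 β,γ to the ketone; no stereocentre is touched.

**Step 9**
Reactants: 16 (3R,3aR,8aR)-6,8a-dimethyl-3-(propan-2-yl)-3-[(trimethylsilyl)oxy]-2,3,3a,5,8,8a-hexahydroazulen-4(1H)-one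
Product: 18 jaeschkeanadiol (3R,3aS,4S,8aR)-6,8a-dimethyl-3-(propan-2-yl)-1,2,3,3a,4,5,8,8a-octahydroazulene-3,4-diol, via hydroxy ketone 17 (not isolated)
Conditions: AcOH/THF/H2O (3:1:1), 23 °C; concentrate; Me4NBH(OAc)3 (5 equiv), MeCN/AcOH (1:1), −30 → 0 °C
Reagents that add atoms: none
Why: Mild acid removes the tertiary silyl ether, then Evans–Saksena hydroxyl-directed reduction delivers hydride intramolecularly from the C4 alkoxyborohydride to the methyl face of the C6 ketone, giving the 1,3-anti diol (4S).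

**Step 10**
Reactants: 19 benzene-1,2-diol (catechol)
Product: 20 2-methoxyphenol (guaiacol)
Conditions: MeI (1.0 equiv), K2CO3 (1.0 equiv), acetone, 56 °C
Reagents that add atoms: iodomethane, CI
Why: Williamson mono-O-methylation; it is statistical, and guaiacol is separated from catechol and the dimethyl ether.

**Step 11**
Reactants: 20 2-methoxyphenol
Product: 21 4-bromo-2-methoxyphenol
Conditions: NBS (1.0 equiv), MeCN, 0 °C
Reagents that add atoms: N-bromosuccinimide, BrN1C(=O)CCC1=O
Why: Electrophilic aromatic bromination goes para to the free hydroxyl, the strongest director.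

**Step 12**
Reactants: 21 4-bromo-2-methoxyphenol
Product: 23 4-hydroxy-3-methoxybenzoic acid (vanillic acid), via dilithio phenolate 22 (not isolated)
Conditions: n-BuLi (1.05 equiv), THF, −78 °C; t-BuLi (2.1 equiv), −78 °C; CO2; 1 M HCl
Reagents that add atoms: carbon dioxide, O=C=O
Why: Deprotonation of the phenol, bromine–lithium exchange and carboxylation of the aryllithium.

**Step 13**
Reactants: 23 4-hydroxy-3-methoxybenzoic acid; 18 jaeschkeanadiol
Product: 27 teferin, via bis-silyl vanillate 24 (not isolated), via acid chloride 25 (not isolated), via silyl-protected ester 26 (not isolated)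
Conditions: 23 (1.5 equiv), TMSCl, Et3N, CH2Cl2, 23 °C; (COCl)2, DMF (cat.), 0 °C; 18, pyridine, DMAP (cat.), 0 → 23 °C; aq. citric acid, MeOH
Reagents that add atoms: none
Why: Acylation of the secondary C6 alcohol (the tertiary C4 alcohol is inert) by an acid chloride whose phenol is transiently masked as a trimethylsilyl ether (silyl ester to acid chloride with oxalyl chloride); the aryl silyl ether is cleaved on work-up and no stereocentre changes.

**Compound list**
1 | methyl 2-methylpropanoate | COC(=O)C(C)C | starting material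
2 | 1-(propan-2-yl)cyclopropan-1-ol | CC(C)C1(O)CC1 | intermediate
3 | 3-methylcyclohex-2-en-1-one | CC1=CC(=O)CCC1 | starting material
4 | zinc bis(4-methyl-3-oxopentan-1-ide), zinc homoenolate | CC(C)C(=O)CC[Zn]CCC(=O)C(C)C | intermediate
5 | (3aS,7aS)-3-hydroxy-7a-methyl-3-(propan-2-yl)octahydro-4H-inden-4-one, cis-fused aldol adduct, both C3 epimers | CC(C)C1(O)CC[C@]2(C)CCCC(=O)[C@H]12 | intermediate
6 | (7aS)-7a-methyl-3-(propan-2-yl)-1,2,5,6,7,7a-hexahydro-4H-inden-4-one | CC(C)C1=C2C(=O)CCC[C@@]2(C)CC1 | intermediate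
7 | (4R,7aS)-7a-methyl-3-(propan-2-yl)-2,4,5,6,7,7a-hexahydro-1H-inden-4-ol (OH cis to the 7a-methyl) | CC(C)C1=C2[C@H](O)CCC[C@@]2(C)CC1 | intermediate
8 | 3,3a-epoxide of 7, oxirane oxygen cis to the hydroxyl and the 7a-methyl | CC(C)[C@]12CC[C@]3(C)CCC[C@@H](O)[C@@]31O2 | intermediate
9 | trimethylsilyl ether of 8 | CC(C)[C@]12CC[C@]3(C)CCC[C@@H](O[Si](C)(C)C)[C@@]31O2 | intermediate
10 | (3R,3aR,7aS)-7a-methyl-3-(propan-2-yl)-3-[(trimethylsilyl)oxy]octahydro-4H-inden-4-one, trans-fused | CC(C)[C@]1(O[Si](C)(C)C)CC[C@]2(C)CCCC(=O)[C@@H]12 | intermediate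
11 | (3R,3aR,7aS)-5,7a-dimethyl-3-(propan-2-yl)-3-[(trimethylsilyl)oxy]octahydro-4H-inden-4-one, both C5 epimers | CC(C)[C@]1(O[Si](C)(C)C)CC[C@]2(C)CCC(C)C(=O)[C@@H]12 | intermediate
12 | 4-(trimethylsilyloxy) 4,5-enol ether of 11 | CC(C)[C@]1(O[Si](C)(C)C)CC[C@]2(C)CCC(C)=C(O[Si](C)(C)C)[C@@H]12 | intermediate
13 | (3R,3aR,7aR)-5,7a-dimethyl-3-(propan-2-yl)-3-[(trimethylsilyl)oxy]-1,2,3,3a,7,7a-hexahydro-4H-inden-4-one | CC(C)[C@]1(O[Si](C)(C)C)CC[C@]2(C)CC=C(C)C(=O)[C@@H]12 | intermediate
14 | lithium alkoxide of the 4-(dibromomethyl) carbinol from 13, carbinol configuration open | CC(C)[C@]1(O[Si](C)(C)C)CC[C@]2(C)CC=C(C)C(O[Li])(C(Br)Br)[C@@H]12 | intermediate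
15 | lithium dienolate of 16 | CC(C)[C@]1(O[Si](C)(C)C)CC[C@]2(C)CC=C(C)C=C(O[Li])[C@@H]12 | intermediate
16 | (3R,3aR,8aR)-6,8a-dimethyl-3-(propan-2-yl)-3-[(trimethylsilyl)oxy]-2,3,3a,5,8,8a-hexahydroazulen-4(1H)-one | CC(C)[C@]1(O[Si](C)(C)C)CC[C@]2(C)CC=C(C)CC(=O)[C@@H]12 | intermediate
17 | (3R,3aR,8aR)-3-hydroxy-6,8a-dimethyl-3-(propan-2-yl)-2,3,3a,5,8,8a-hexahydroazulen-4(1H)-one | CC(C)[C@]1(O)CC[C@]2(C)CC=C(C)CC(=O)[C@@H]12 | intermediate
18 | jaeschkeanadiol, (3R,3aS,4S,8aR)-6,8a-dimethyl-3-(propan-2-yl)-1,2,3,3a,4,5,8,8a-octahydroazulene-3,4-diol | CC(C)[C@]1(O)CC[C@]2(C)CC=C(C)C[C@H](O)[C@@H]12 | intermediate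
19 | benzene-1,2-diol (catechol) | Oc1ccccc1O | starting material
20 | 2-methoxyphenol | COc1ccccc1O | intermediate
21 | 4-bromo-2-methoxyphenol | COc1cc(Br)ccc1O | intermediate
22 | lithium 4-lithio-2-methoxyphenolate | [Li]Oc1ccc([Li])cc1OC | intermediate
23 | 4-hydroxy-3-methoxybenzoic acid | COc1cc(C(=O)O)ccc1O | intermediate
24 | trimethylsilyl 3-methoxy-4-[(trimethylsilyl)oxy]benzoate | COc1cc(C(=O)O[Si](C)(C)C)ccc1O[Si](C)(C)C | intermediate
25 | 3-methoxy-4-[(trimethylsilyl)oxy]benzoyl chloride | COc1cc(C(Cl)=O)ccc1O[Si](C)(C)C | intermediate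
26 | O-trimethylsilyl teferin (phenol silyl ether) | COc1cc(C(=O)O[C@H]2CC(C)=CC[C@@]3(C)CC[C@@](O)(C(C)C)[C@H]23)ccc1O[Si](C)(C)C | intermediate
27 | teferin, (3R,3aS,4S,8aR)-3-hydroxy-6,8a-dimethyl-3-(propan-2-yl)-1,2,3,3a,4,5,8,8a-octahydroazulen-4-yl 4-hydroxy-3-methoxybenzoate | COc1cc(C(=O)O[C@H]2CC(C)=CC[C@@]3(C)CC[C@@](O)(C(C)C)[C@H]23)ccc1O | target

**Totals**
Total step count: 13. Longest linear sequence: 10 steps (steps 1–9, then 13); steps 10–12 are the three-step side branch to vanillic acid.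

**Three steps most likely to fail**

Step 2 (proposed new method). Ethyl transfer, a slow homoenolate transfer to the β,β-disubstituted enone, or low enantioselectivity are the likely failures. Fallback with known chemistry, setting out from 2 and 3 and returning at 6: NBS ring-opening of 2 gives 1-bromo-4-methylpentan-3-one F1; ketalisation (ethylene glycol, TsOH) gives 2-(2-bromoethyl)-2-(propan-2-yl)-1,3-dioxolane F2; its Grignard reagent (Mg, THF) is added to 3 under established copper–NHC catalysis (Cu(OTf)2, chiral imidazolinium salt, Et2O, 0 °C) to give (S)-3-methyl-3-{2-[2-(propan-2-yl)-1,3-dioxolan-2-yl]ethyl}cyclohexan-1-one F3; aqueous HCl then TsOH in hot toluene removes the ketal and effects the aldol condensation to 6.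

Step 5. Both epoxide carbons are fully substituted, so opening at C4 (elimination or alkyl shift) can compete with the wanted hydride shift. Fallback, setting out from 8 and returning at 10: Dess–Martin oxidation gives the epoxy ketone (7aS)-3,3a-epoxy-7a-methyl-3-(propan-2-yl)octahydro-4H-inden-4-one F4; SmI2 in THF/MeOH at −90 °C cleaves the α-C–O bond, and the samarium enolate is expected to protonate on the face away from the methyl and the solvated C3 alkoxide (to be confirmed), giving (3R,3aR,7aS)-3-hydroxy-7a-methyl-3-(propan-2-yl)octahydro-4H-inden-4-one F5; TMSOTf/2,6-lutidine then gives 10.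

Step 8. The congested ring-fusion carbon may migrate instead of the alkenyl carbon, the hindered ketone may enolise, or the β,γ-enone may slip into conjugation. Fallback, setting out from 13 and returning at 18, uses a regiospecific cyclopropylcarbinyl-to-homoallyl ring expansion:
- t-BuOOH/DBU epoxidises the enone anti to the methyl, giving the 5,6-epoxy ketone of 13 F6.
- Wharton transposition (N2H4·H2O, AcOH, MeOH) gives the allylic alcohol 5,7a-dimethyl-3-(propan-2-yl)-3-[(trimethylsilyl)oxy]-2,3,3a,6,7,7a-hexahydro-1H-inden-6-ol F7.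
- Hydroxyl-directed Simmons–Smith reaction (Et2Zn, CH2I2) gives the cyclopropyl carbinol F8, with the cyclopropane on the face of H5.
- HClO4 (cat.) in aqueous dioxane ionises the carbinol; the internal cyclopropane bond opens to form C8=C9, water attacks C6 anti to the breaking bond, and the silyl ether is hydrolysed, giving 18 directly.

Further compounds
F1 | step 2 | 1-bromo-4-methylpentan-3-one | CC(C)C(=O)CCBr
F2 | step 2 | 2-(2-bromoethyl)-2-(propan-2-yl)-1,3-dioxolane | CC(C)C1(CCBr)OCCO1
F3 | step 2 | (S)-3-methyl-3-{2-[2-(propan-2-yl)-1,3-dioxolan-2-yl]ethyl}cyclohexan-1-one | CC(C)C1(CC[C@]2(C)CCCC(=O)C2)OCCO1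
F4 | step 5 | (7aS)-3,3a-epoxy-7a-methyl-3-(propan-2-yl)octahydro-4H-inden-4-one, oxirane oxygen cis to the 7a-methyl | CC(C)[C@]12CC[C@]3(C)CCCC(=O)[C@@]31O2
F5 | step 5 | (3R,3aR,7aS)-3-hydroxy-7a-methyl-3-(propan-2-yl)octahydro-4H-inden-4-one | CC(C)[C@]1(O)CC[C@]2(C)CCCC(=O)[C@@H]12
F6 | step 8 | 5,6-epoxy ketone of 13, oxirane oxygen trans to the 7a-methyl | CC(C)[C@]1(O[Si](C)(C)C)CC[C@]2(C)C[C@@H]3O[C@]3(C)C(=O)[C@@H]12
F7 | step 8 | 5,7a-dimethyl-3-(propan-2-yl)-3-[(trimethylsilyl)oxy]-2,3,3a,6,7,7a-hexahydro-1H-inden-6-ol, C6 hydroxyl trans to the 7a-methyl | CC(C)[C@]1(O[Si](C)(C)C)CC[C@]2(C)C[C@H](O)C(C)=C[C@@H]12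
F8 | step 8 | 4,5-methano (cyclopropane) derivative of F7, cyclopropane cis to the C6 hydroxyl and to H3a | CC(C)[C@]1(O[Si](C)(C)C)CC[C@]2(C)C[C@H](O)[C@]3(C)C[C@@H]3[C@@H]12
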